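**Plan**

1. Retrosynthesis: the two O–CH3 bonds are cut first (the catechol is carried as its dimethyl ether). The lactam bond N1–C5 is cut next, together with N1–C2, which leads back to cyclobutanone and a benzylic azide. The benzylic C–N3 and C–Br bonds and the three aryl C–Br bonds are cut last, back to 3,4-dimethoxytoluene.
2. Forward: the benzene ring is bought and brominated at all three free positions, so no regiochemical choice arises. The methyl group becomes CH2Br, then CH2N3. The lactam ring arises last, in one nitrogen-insertion event, and the methyl ethers are then removed.
3. Enabling feature: in the pyrrolidinone ring N1 lies between the carbonyl carbon C2 and the methylene C5, and C3, C4 and C5 carry only hydrogen. The ring is therefore a symmetric cyclobutanone with the benzylic nitrogen inserted between the carbonyl carbon and one alpha carbon, and the nitrogen substituent is a primary benzylic carbon that can carry an azide.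
4. Key event (Schmidt reaction): C5 is held on C2 in a temporary four-membered ring and the nitrogen carries N2 as leaving group. The 1,2-shift of C5 from C2 to N1 closes the lactam, and the temporary C2–C5 bond and the N2 group are both lost in the same step.
5. Stereochemistry: the target has no stereocentre and no double-bond geometry, so none is set.

Key step: step 4

Remark on the chemistry: the titanium-bound adduct 8 is drawn as the metal-free zwitterion, the boron-bound intermediate 10 as the cyclic bromoborane, and intermediate 3 as the dibromide expected from the directing effects.

**Route**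

Step 1
Reactants: 1 homoveratrole (3,4-dimethoxytoluene)
Product: 4 aryl tribromide (2,3,6-tribromo-4,5-dimethoxytoluene), via 2-bromo-4,5-dimethoxytoluene 2 (not isolated), via 2,6-dibromo-3,4-dimethoxytoluene 3 (not isolated)
Conditions: Br2 (4 equiv), CH2Cl2, 0 °C; then FeBr3 (cat.), 40 °C, dark; aq. Na2S2O3 work-up
Reagents that add atoms: bromine, BrBr
Why: Electrophilic aromatic bromination, in which the two methoxy groups and the methyl group activate all three free ring positions, so that bromine enters para to the 3-methoxy group first (2), then between the methyl and the 3-methoxy group (3) and last, with FeBr3 as Lewis acid, next to the 4-methoxy group, and since every free position ends up brominated no regiochemical choice has to be made.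

Step 2
Reactants: 4 aryl tribromide (2,3,6-tribromo-4,5-dimethoxytoluene)
Product: 5 benzylic bromide (2,3,6-tribromo-4,5-dimethoxybenzyl bromide)
Conditions: NBS (1.1 equiv), AIBN (cat.), PhCF3, 80 °C
Reagents that add atoms: N-bromosuccinimide, O=C1CCC(=O)N1Br
Why: Wohl–Ziegler benzylic bromination, a radical chain in which the benzylic C–H bonds are the only ones weak enough for abstraction by a bromine atom, while the fully substituted ring offers no site for electrophilic attack and the two ortho bromines slow a second bromination of the CH2Br group.

Step 3
Reactants: 5 benzylic bromide (2,3,6-tribromo-4,5-dimethoxybenzyl bromide)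
Product: 6 benzylic azide (2,3,6-tribromo-4,5-dimethoxybenzyl azide)
Conditions: NaN3 (1.5 equiv), DMF, rt
Reagents that add atoms: sodium azide, [Na+].[N-]=[N+]=[N-]
Why: SN2 substitution of a primary benzylic bromide by azide in a dipolar aprotic solvent, which should be fast in spite of the two ortho bromines, whereas the aryl bromides lack the activation needed for nucleophilic aromatic substitution.

Step 4
Reactants: 6 benzylic azide (2,3,6-tribromo-4,5-dimethoxybenzyl azide); 7 cyclobutanone
Product: 9 N-(2,3,6-tribromo-4,5-dimethoxybenzyl)pyrrolidin-2-one, via azidohydrin adduct 8 (not isolated)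
Conditions: 7 (3 equiv), TiCl4 (3 equiv), CH2Cl2, 0 °C to rt; then H2O
Reagents that add atoms: none
Why: Intermolecular Schmidt reaction of an alkyl azide with a ketone: TiCl4 activates the strained carbonyl group of 7, the alkylated nitrogen of azide 6 adds to it to give the titanium-bound azidohydrin 8 (an aminodiazonium alkoxide), and a ring CH2 antiperiplanar to the departing N2 shifts from carbon to nitrogen. This 1,2-shift forms the N1–C5 bond and at the same moment turns the four-membered carbocycle into the five-membered lactam, so the ring is closed by ring enlargement (a 1,2-migration from carbon to nitrogen, not an exo or endo attack along a chain), and the carbon that the nitrogen attacked becomes C2. The closest known reaction type is the TiCl4-promoted Schmidt reaction of primary alkyl and benzyl azides with cyclic ketones, in which cyclobutanone should be an especially willing partner because addition and ring enlargement both release strain. No stereocentre is formed. The step needs chemoselectivity for nitrogen insertion over acid-induced decomposition of the benzylic azide (loss of N2 with aryl or hydride shift to an iminium ion and Mannich-type capture); this is secured by the aprotic Lewis acid in place of a protic superacid, by the three electron-withdrawing bromines, which make the aryl group a poor migrating group and the benzylic carbon a poor cation, and by the excess of the electrophilic ketone. Regioselectivity of migration is no issue because the two alpha carbons of 7 are equivalent, and the aryl bromides and methyl ethers are inert to TiCl4 at these temperatures.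

Step 5
Reactants: 9 N-(2,3,6-tribromo-4,5-dimethoxybenzyl)pyrrolidin-2-one
Product: 11 N-(2,3,6-tribromo-4,5-dihydroxybenzyl)pyrrolidin-2-one (target CNP0121188.0), via cyclic bromoborane 10 (not isolated)
Conditions: BBr3 (4 equiv), CH2Cl2, −78 °C to rt; then H2O
Reagents that add atoms: none
Why: Ether cleavage by BBr3 (Lewis-acid demethylation), in which boron binds each methoxy oxygen and bromide takes the methyl group by SN2 to leave the cyclic bromoborane 10 that water hydrolyses to the catechol, while the lactam and the aryl bromides are inert and the three electron-withdrawing bromines hold the benzylic C–N bond against ionisation.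

**Compound list**

1 | homoveratrole (3,4-dimethoxytoluene) | Cc1ccc(OC)c(OC)c1 | starting material
2 | 2-bromo-4,5-dimethoxytoluene (not isolated) | Cc1cc(OC)c(OC)cc1Br | intermediate
3 | 2,6-dibromo-3,4-dimethoxytoluene (not isolated) | Cc1c(Br)c(OC)c(OC)cc1Br | intermediate
4 | 2,3,6-tribromo-4,5-dimethoxytoluene | Cc1c(Br)c(OC)c(OC)c(Br)c1Br | intermediate
5 | 2,3,6-tribromo-4,5-dimethoxybenzyl bromide | BrCc1c(Br)c(OC)c(OC)c(Br)c1Br | intermediate
6 | 2,3,6-tribromo-4,5-dimethoxybenzyl azide | [N-]=[N+]=NCc1c(Br)c(OC)c(OC)c(Br)c1Br | intermediate
7 | cyclobutanone | O=C1CCC1 | starting material
8 | azidohydrin adduct, N-(1-oxidocyclobutyl)-N-(2,3,6-tribromo-4,5-dimethoxybenzyl)aminodiazonium, titanium-bound in the flask (not isolated) | [O-]C1(CCC1)N(Cc1c(Br)c(OC)c(OC)c(Br)c1Br)[N+]#N | intermediate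
9 | N-(2,3,6-tribromo-4,5-dimethoxybenzyl)pyrrolidin-2-one | O=C1CCCN1Cc1c(Br)c(OC)c(OC)c(Br)c1Br | intermediate
10 | cyclic bromoborane, 1-[(2,4,6,7-tetrabromo-1,3,2-benzodioxaborol-5-yl)methyl]pyrrolidin-2-one (not isolated) | O=C1CCCN1Cc1c(Br)c2OB(Br)Oc2c(Br)c1Br | intermediate
11 | N-(2,3,6-tribromo-4,5-dihydroxybenzyl)pyrrolidin-2-one | O=C1CCCN1Cc1c(Br)c(O)c(O)c(Br)c1Br | target

**Summary**

Total step count: 5. Longest linear sequence: 5 steps (from 1; cyclobutanone 7 is bought).

Steps most likely to fail:

Step 4 (key step). The azide may lose N2 under the Lewis acid before it has added to the ketone (aryl or hydride shift to an iminium ion, then Mannich-type capture), or the nitrogen, screened by the two ortho bromines, may add too slowly. The fallback sets out from 6 and comes back at 9, forming the same N1–C5 bond by a conventional ring closure. Staudinger reduction of 6 (PPh3, THF, then H2O, 50 °C) should pass through the iminophosphorane F1 to the benzylamine F2. Acylation with 4-chlorobutanoyl chloride (Et3N, CH2Cl2, 0 °C) should give the 4-chlorobutanamide F3. Treatment with NaH (THF, 0 °C to rt) should close the ring by 5-exo-tet N-alkylation of the amidate to give 9.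

Step 1. The third bromination may stall on a ring already deactivated by two bromines, and forcing the conditions may bring on benzylic bromination or ether cleavage. The fallback sets out from 1 and comes back at 4, brominating at the far more reactive free-catechol level. Demethylation of 1 (48% aq. HBr, AcOH, reflux) should give 4-methylcatechol F4. Bromination without catalyst (Br2, 3.1 equiv, AcOH, rt) should fill the three free positions to give 3,4,6-tribromo-5-methylcatechol F5. Methylation of both phenols (MeI, K2CO3, DMF, rt) should return 4.

Step 2. Hydrogen abstraction from a methyl group buttressed by two ortho bromines may be slow, or bromination may run on to the dibromomethyl stage. The fallback sets out from 4 and comes back at 6, replacing the radical halogenation by an oxidation and reduction sequence. Oxidation of the methyl group (KMnO4, pyridine/H2O, reflux, then acid) should give 2,3,6-tribromo-4,5-dimethoxybenzoic acid F6. Reduction with BH3·THF (THF, 0 °C to reflux), which leaves aryl bromides untouched, should give the benzyl alcohol F7. Azidation with diphenylphosphoryl azide and DBU (toluene, rt to 60 °C) should give 6 by phosphate activation and SN2 displacement.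

**Further compounds**

F1 | step 4 | N-(2,3,6-tribromo-4,5-dimethoxybenzyl)iminotriphenylphosphorane (not isolated) | c1ccc(cc1)P(=NCc1c(Br)c(OC)c(OC)c(Br)c1Br)(c1ccccc1)c1ccccc1
F2 | step 4 | (2,3,6-tribromo-4,5-dimethoxyphenyl)methanamine | NCc1c(Br)c(OC)c(OC)c(Br)c1Br
F3 | step 4 | 4-chloro-N-(2,3,6-tribromo-4,5-dimethoxybenzyl)butanamide | O=C(CCCCl)NCc1c(Br)c(OC)c(OC)c(Br)c1Br
F4 | step 1 | 4-methylcatechol (4-methylbenzene-1,2-diol) | Cc1ccc(O)c(O)c1
F5 | step 1 | 3,4,6-tribromo-5-methylbenzene-1,2-diol | Cc1c(Br)c(O)c(O)c(Br)c1Br
F6 | step 2 | 2,3,6-tribromo-4,5-dimethoxybenzoic acid | OC(=O)c1c(Br)c(OC)c(OC)c(Br)c1Br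
F7 | step 2 | (2,3,6-tribromo-4,5-dimethoxyphenyl)methanol | OCc1c(Br)c(OC)c(OC)c(Br)c1Br
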